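**Amounts first.** Each flask is charged with free monomer and initiator and then left for a time, and I asked which of these had to be known well.

| flask | free monomer | initiator | remark | time |
|---|---|---|---|---|
| gamma | 0.035 M | 3 mol% | run made earlier |  |
| ochre | 0.035 M | 2 mol% |  | 1.5 h |
| amber | 0.0080 M | 2 mol% |  | 1.5 h |

gamma run (percent of the free monomer charged)

| time / min | monomer in chains / % | free monomer / % |
|---|---|---|
| 4.00 | 1.1 | 98.6 |
| 8.00 | 3.2 | 95.5 |
| 10.0 | 4.1 | 95.8 |
| 15.0 | 9.3 | 91.1 |
| 20.0 | 13.8 | 85.9 |

(each reading ± 0.5 percentage points)

- the average divides the monomer in chains by the number of chains begun, living and dead together
- on the list of suspects stand: free monomer + initiator -> living end + monomer in chains; free monomer + living end -> monomer in chains + living end; living end + monomer in chains -> dead end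
- the earlier runs do not show the number of chains; that part of a forecast is a guess
- no earlier run changes the charge of initiator; that part of a forecast is a guess

- which of the two ends with the longer chains by the average number of monomer units in a chain (chains begun, living or dead) ("neither" if they lie within 10%) (ochre / amber / neither)
- average number of monomer units in a chain (chains begun, living or dead) at the end, ochre
- average number of monomer units in a chain (chains begun, living or dead) at the end, amber

**What matters.** The starting step and the growing step on the list each take one free monomer. While free monomer stays near its charge, each step is pseudo-first-order in its partner, so free monomer and time enter as their product. I carried the exposure ratio, free monomer charged times time over that product at gamma's last reading: 1.03 for amber, 4.50 for ochre. While living ends survive, an error in free monomer or time moves the length in proportion. While living ends survive, I expected the initiator loading to cancel from the length, with chains begun and monomer in chains both scaling with it, but once living ends die that need not hold, and monomer in chains itself follows the loading. The dying step takes a living end and monomer in chains, which both scale with the charge at fixed loading, so at fixed loading it goes by the same exposure; but gamma's loading differs from ochre's and the runs barely show this step, so ochre stayed uncertain.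

**My number.** Amber stood about where gamma stood at its last reading, so I scaled that reading of 13.8%, scatter 0.5 percentage points, by the loadings and the squared ratio, which gave 9.73% in chains. Going round once with each flask's mean free monomer moved the ratio to 1.05 and monomer in chains to 10.2%. Amber's length should match gamma's, which the runs do not show.

**The forecast.** It named ochre as longer, with 33 for ochre (range 20 to 90) and 10 for amber (range 6 to 28), holding that “both steps are slower at the lower concentrations”.

**The flasks.** Ochre ended longer, at 20.6 against 11.9 for amber.

    free monomer + initiator → living end + monomer in chains (k = 0.0132 M⁻¹ s⁻¹)
    free monomer + living end → monomer in chains + living end, rate k2*[living end]*[free monomer] (k = 0.507 M⁻¹ s⁻¹)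
    living end + monomer in chains → dead end (k = 0.0932 M⁻¹ s⁻¹)

Amber, at ratio 1.03, held 10.0% monomer in chains against my 10.2%, and its length stood close to gamma's 11.1. Ochre, at ratio 4.50, reached 1.85 times gamma's length. At 0.538 h in ochre, the half-life of a living end by the dying step was 0.32 h, shorter than the 0.51 h of initiator by the starting step. At 1.50 h ochre held 4.66 × 10⁻⁵ M living end, with 63.1% of its free monomer still unused.

The runs were computed with made-up constants; the scatter is artificial.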